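The question was when, within the time allowed, this flask holds most loose adduct, and how much.

* time, not beyond 12 min, at which the flask holds most loose adduct
* the amount of loose adduct, in percent of the substrate charged, at that time

| flask | substrate | reagent | remark | time |
|---|---|---|---|---|
| gamma | 0.56 M | 0.44 M (fed, over 1.0 min) | run made earlier; the fed solution adds 0.20 times the starting volume |  |
| delta | 0.88 M | 0.44 M (fed, over 1.0 min) | run made earlier; the fed solution adds 0.20 times the starting volume |  |
| flask | 0.40 M | 0.440 M (fed, over 1.0 min) | the fed solution adds 0.20 times the starting volume | 12 min |

| run | time / min | loose adduct / % | target / % |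
|---|---|---|---|
| gamma | 0.333 | 3.4 | 0 |
| gamma | 1.33 | 14.7 | 6.1 |
| gamma | 4.00 | 6.3 | 21.9 |
| gamma | 15.0 | 0.2 | 23.2 |
| delta | 0.333 | 2.9 | 0 |
| delta | 1.33 | 12.8 | 5.6 |
| delta | 4.00 | 3.7 | 19.2 |
| delta | 15.0 | 0.8 | 17.0 |

(each reading ± 0.5 percentage points)

- charges are per starting volume, the dose included; the dosed solution carries all of it
- a reading or a percentage of target counts all its forms, free or not

I read the two runs column against column, since both have the flask's reagent charge and feed and differ in substrate. At 1.33 min gamma held 14.7 % of loose adduct and delta 12.8 %. The substrate charge differed by a factor 1.57, but these percentages differed by a factor of 1.15. I took from this that, with the reagent charge held, the percentage of loose adduct moved little with the substrate charge, and upward as that charge fell.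

The next row showed gamma down to 6.3 % at 4.00 min. The earlier reading came just after the feed ended, so I put the flask's top near that reading, 1.33 min.

For the height, I continued the small drift between the runs down to the flask's [substrate], which gave 15.7 %. Dividing by the reagent charge gave the capture share, the top percentage of loose adduct per molar of reagent charged: 0.356 /M.

The forecast gave 16 % at 1.5 min, later than my time, on the ground that “Lower substrate means reagent lives longer”.

The flask gave 16.3 % at 1.49 min.

    substrate + target ⇌ idle adduct, settled at all times (K = 2.80 /M)
    target ⇌ isomer of the product (K = 1.30, k = 0.00210 /s)
    loose adduct → side product (k = 0.00940 /s)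
    loose adduct → target (k = 0.0110 /s)
    substrate + reagent ⇌ loose adduct (K = 4.90 /M, k = 0.0250 /M/s)

On the flask, the capture share comes to 0.370 /M against my 0.356 /M. The neighbour flask differs in its reagent, 0.75 M, which is 1.88 equiv on substrate. My capture share promised it 26.7 %, but it reached 23.8 %, a share of 0.317 /M. Its top therefore stood 2.9 percentage points below the reckoning.

(The runs are calculated on assumed constants; the scatter is artificial.)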